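**Retrosynthetic overview**
1. Target ⇒ hydrogenolysis of three aryl benzyl ethers ⇒ LiAlH4 opening of a cis-fused furo[3,4-c]furan-1-one (3,7-dioxabicyclo[3.3.0]octan-2-one). Its lactone C–O bond is the 7R carbinol and its carbonyl is C9'.
2. Furofuranone ⇒ one-flask union of a Sharpless epoxy alcohol (guaiacyl C7–C9 unit) with a diallyl arylidenemalonate (catechol C7'–C9' unit): C7'–O by oxa-Michael addition, C8–C8' by 5-exo epoxide opening with inversion, O–C9' by lactonisation, then loss of the spare allyl ester.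
3. Ring order: oxolane first, γ-lactone second, both in the same flask. The lactone is later opened reductively, leaving the single oxolane of the target.
4. Epoxy alcohol ⇒ O-benzylvanillin (Wittig, i-Bu2AlH, Sharpless epoxidation); arylidenemalonate ⇒ 3,4-bis(benzyloxy)benzaldehyde + diallyl malonate (Knoevenagel).

Assumption: lignan numbering is used in the explanations (C7–C9 = guaiacyl propane unit, C7'–C9' = catechol propane unit), and the given SMILES defines the target.

**Route**

Step 1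
Reactants: 1 4-(benzyloxy)-3-methoxybenzaldehyde; 2 ethyl (triphenylphosphoranylidene)acetate
Product: 3 ethyl (E)-3-[4-(benzyloxy)-3-methoxyphenyl]prop-2-enoate
Conditions: 2 (1.1 equiv), PhMe, 90 °C, 4 h
Reagents that add atoms: none
Why: Wittig olefination with a stabilised ylide is reliably E-selective with aromatic aldehydes and leaves the benzyl ether untouched; no stereocentre is formed.

Step 2
Reactants: 3 ethyl (E)-3-[4-(benzyloxy)-3-methoxyphenyl]prop-2-enoate
Product: 4 (E)-3-[4-(benzyloxy)-3-methoxyphenyl]prop-2-en-1-ol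
Conditions: i-Bu2AlH (2.3 equiv), CH2Cl2, −78 → 0 °C; Rochelle salt work-up
Reagents that add atoms: none
Why: Ester reduction by 1,2-hydride delivery gives the allylic alcohol without touching the alkene geometry; no stereocentre is formed.

Step 3
Reactants: 4 (E)-3-[4-(benzyloxy)-3-methoxyphenyl]prop-2-en-1-ol
Product: 5 [(2S,3S)-3-[4-(benzyloxy)-3-methoxyphenyl]oxiran-2-yl]methanol
Conditions: Ti(OiPr)4 (10 mol %), L-(+)-DIPT (12 mol %), t-BuOOH (2 equiv, anhydrous), 4 Å MS, CH2Cl2, −25 °C; NaOH/brine work-up, Et3N-deactivated silica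
Reagents that add atoms: tert-butyl hydroperoxide, CC(C)(C)OO
Why: Sharpless asymmetric epoxidation with L-(+)-tartrate gives the (2S,3S)-glycidol from an (E)-3-arylallyl alcohol (as for cinnamyl alcohol), which sets the C7 oxygen stereocentre and the C8 centre that is inverted in step 5.

Step 4
Reactants: 6 3,4-bis(benzyloxy)benzaldehyde; 7 diallyl malonate
Product: 8 diallyl 2-[3,4-bis(benzyloxy)benzylidene]malonate
Conditions: piperidine (10 mol %), AcOH (10 mol %), PhMe, reflux, Dean–Stark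
Reagents that add atoms: none
Why: Knoevenagel condensation driven by azeotropic removal of water; the malonate is symmetric, so no alkene isomers or stereocentres arise.

Step 5
Reactants: 5 [(2S,3S)-3-[4-(benzyloxy)-3-methoxyphenyl]oxiran-2-yl]methanol; 8 diallyl 2-[3,4-bis(benzyloxy)benzylidene]malonate
Product: 12 (3R,3aR,6S,6aS)-3-[4-(benzyloxy)-3-methoxyphenyl]-6-[3,4-bis(benzyloxy)phenyl]tetrahydro-1H,3H-furo[3,4-c]furan-1-one, via oxa-Michael adduct 9 (not isolated), via oxolane diester 10 (not isolated), via allyl ester lactone 11 (not isolated)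
Conditions: 5 (1.0 equiv), 8 (1.05 equiv), KOt-Bu (0.2 equiv), 1,4-dioxane–DMSO (4:1), 20 → 40 °C; then HCO2H (4 equiv), Et3N (5 equiv), Pd(OAc)2 (5 mol %), PPh3 (20 mol %), 100 °C
Reagents that add atoms: none
Why: Proposed new method: the alkoxide of 5 adds reversibly to the doubly activated alkene of 8 (oxa-Michael), the malonate anion opens the tethered epoxide 5-exo at C8 with inversion while C7 keeps its oxygen (so the Sharpless epoxide fixes 7R and 8R), the freed benzylic alkoxide lactonises onto the syn ester (cis ring fusion) and releases allyloxide to carry the chain, the aryl group on C7' is expected to end up trans to the C8 side chain because that ring closure leaves only one substituent cis to each ester, and formate with zerovalent palladium then removes the spare allyl ester with decarboxylation and protonation that can only restore the cis fusion; the closest known chemistry is the alkoxide/alkylidenemalonate oxa-Michael–cyclisation of three-component tetrahydrofuran syntheses, intramolecular malonate–epoxide opening, and the Tsuji deallylative decarboxylation.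

Step 6
Reactants: 12 (3R,3aR,6S,6aS)-3-[4-(benzyloxy)-3-methoxyphenyl]-6-[3,4-bis(benzyloxy)phenyl]tetrahydro-1H,3H-furo[3,4-c]furan-1-one
Product: 13 (R)-[4-(benzyloxy)-3-methoxyphenyl]{(3R,4R,5S)-5-[3,4-bis(benzyloxy)phenyl]-4-(hydroxymethyl)oxolan-3-yl}methanol
Conditions: LiAlH4 (2 equiv), THF, 0 °C → rt; Fieser work-up
Reagents that add atoms: none
Why: Lactone reduction with LiAlH4 cleaves only the acyl C–O bond, so C9' becomes the hydroxymethyl group and C7 keeps its oxygen with retention as the free 7R alcohol; no stereocentre is touched.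

Step 7
Reactants: 13 (R)-[4-(benzyloxy)-3-methoxyphenyl]{(3R,4R,5S)-5-[3,4-bis(benzyloxy)phenyl]-4-(hydroxymethyl)oxolan-3-yl}methanol
Product: 14 (R)-[(3R,4R,5S)-5-(3,4-dihydroxyphenyl)-4-(hydroxymethyl)oxolan-3-yl](4-hydroxy-3-methoxyphenyl)methanol
Conditions: H2 (1 atm), 10% Pd/C, EtOAc–EtOH (1:1), rt, stopped at 3 equiv H2
Reagents that add atoms: none
Why: Catalytic hydrogenolysis of aryl benzyl ethers under neutral conditions is faster than cleavage of the benzylic alcohol or the cyclic benzylic ether, so the three phenols are released without touching the stereocentres.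

**Compound list**
1 | 4-(benzyloxy)-3-methoxybenzaldehyde (O-benzylvanillin) | COc1cc(C=O)ccc1OCc1ccccc1 | starting material
2 | ethyl (triphenylphosphoranylidene)acetate | CCOC(=O)C=P(c1ccccc1)(c1ccccc1)c1ccccc1 | starting material
3 | ethyl (E)-3-[4-(benzyloxy)-3-methoxyphenyl]prop-2-enoate | CCOC(=O)/C=C/c1ccc(OCc2ccccc2)c(OC)c1 | intermediate
4 | (E)-3-[4-(benzyloxy)-3-methoxyphenyl]prop-2-en-1-ol | OC/C=C/c1ccc(OCc2ccccc2)c(OC)c1 | intermediate
5 | [(2S,3S)-3-[4-(benzyloxy)-3-methoxyphenyl]oxiran-2-yl]methanol (trans epoxide) | OC[C@@H]1O[C@H]1c2ccc(OCc3ccccc3)c(OC)c2 | intermediate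
6 | 3,4-bis(benzyloxy)benzaldehyde | O=Cc1ccc(OCc2ccccc2)c(OCc3ccccc3)c1 | starting material
7 | diallyl malonate | C=CCOC(=O)CC(=O)OCC=C | starting material
8 | diallyl 2-[3,4-bis(benzyloxy)benzylidene]malonate | C=CCOC(=O)C(=Cc1ccc(OCc2ccccc2)c(OCc3ccccc3)c1)C(=O)OCC=C | intermediate
9 | diallyl 2-[(S)-[3,4-bis(benzyloxy)phenyl]{[(2S,3S)-3-[4-(benzyloxy)-3-methoxyphenyl]oxiran-2-yl]methoxy}methyl]malonate (present as its enolate) | C=CCOC(=O)C(C(=O)OCC=C)[C@H](OC[C@@H]1O[C@H]1c2ccc(OCc3ccccc3)c(OC)c2)c4ccc(OCc5ccccc5)c(OCc6ccccc6)c4 | intermediate (not isolated)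
10 | diallyl (2R,4R)-2-[3,4-bis(benzyloxy)phenyl]-4-[(R)-[4-(benzyloxy)-3-methoxyphenyl](hydroxy)methyl]oxolane-3,3-dicarboxylate (present as its alkoxide; aryl at C2 trans to the C4 side chain) | C=CCOC(=O)C1(C(=O)OCC=C)[C@@H](c2ccc(OCc3ccccc3)c(OCc4ccccc4)c2)OC[C@@H]1[C@@H](O)c5ccc(OCc6ccccc6)c(OC)c5 | intermediate (not isolated)
11 | allyl (3R,3aR,6R,6aS)-3-[4-(benzyloxy)-3-methoxyphenyl]-6-[3,4-bis(benzyloxy)phenyl]-1-oxotetrahydro-1H,3H-furo[3,4-c]furan-6a(6H)-carboxylate (cis-fused) | COc1cc([C@@H]2OC(=O)[C@@]3(C(=O)OCC=C)[C@@H]2CO[C@@H]3c4ccc(OCc5ccccc5)c(OCc6ccccc6)c4)ccc1OCc7ccccc7 | intermediate (not isolated)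
12 | (3R,3aR,6S,6aS)-3-[4-(benzyloxy)-3-methoxyphenyl]-6-[3,4-bis(benzyloxy)phenyl]tetrahydro-1H,3H-furo[3,4-c]furan-1-one (cis-fused; C3 aryl endo, C6 aryl exo) | COc1cc([C@@H]2OC(=O)[C@H]3[C@@H]2CO[C@@H]3c4ccc(OCc5ccccc5)c(OCc6ccccc6)c4)ccc1OCc7ccccc7 | intermediate
13 | (R)-[4-(benzyloxy)-3-methoxyphenyl]{(3R,4R,5S)-5-[3,4-bis(benzyloxy)phenyl]-4-(hydroxymethyl)oxolan-3-yl}methanol | COc1cc([C@H](O)[C@H]2CO[C@H](c3ccc(OCc4ccccc4)c(OCc5ccccc5)c3)[C@H]2CO)ccc1OCc6ccccc6 | intermediate
14 | (R)-[(3R,4R,5S)-5-(3,4-dihydroxyphenyl)-4-(hydroxymethyl)oxolan-3-yl](4-hydroxy-3-methoxyphenyl)methanol | COc1cc([C@H](O)[C@H]2CO[C@H](c3ccc(O)c(O)c3)[C@H]2CO)ccc1O | target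

**Totals and risks**

Total step count: 7. Longest linear sequence: 6 steps (1 → 3 → 4 → 5 → 12 → 13 → 14); the second branch (6 + 7 → 8) is one step.

The three steps most likely to fail are step 5, step 3 and step 7.

First, step 5. The cascade is untested. The alkoxide of 5 may undergo Payne rearrangement before it adds to 8. The malonate anion may attack benzylic C7 (giving a six-membered ether) instead of C8. Control at C7' rests on a modest steric preference; the minor epimer would be the lactone with both aryl groups on the concave face, to be separated at 12. The fallback sets out from 6 and 5 and returns at 12; it fixes C7' before ring closure and uses a singly activated carbanion. Aldehyde 6 is treated with LiCH2CN (THF, −78 °C), and lipase resolution of the racemic alcohol (vinyl acetate; enzyme picked from a commercial panel to acetylate the unwanted enantiomer) leaves (S)-3-[3,4-bis(benzyloxy)phenyl]-3-hydroxypropanenitrile F1. Epoxy alcohol 5 is converted (TsCl, Et3N, DMAP) into [(2S,3S)-3-[4-(benzyloxy)-3-methoxyphenyl]oxiran-2-yl]methyl 4-methylbenzenesulfonate F2. The sodium alkoxide of F1 (NaH, DMF, −20 °C) is alkylated by F2 to give (S)-3-[3,4-bis(benzyloxy)phenyl]-3-{[(2S,3S)-3-[4-(benzyloxy)-3-methoxyphenyl]oxiran-2-yl]methoxy}propanenitrile F3. KHMDS (PhMe, −78 → 0 °C) then effects a Stork epoxynitrile cyclisation (5-exo, inversion at C8). The nitrile epimer that is cis to the new alkoxide is trapped as the bicyclic imidate (3R,3aR,6S,6aS)-3-[4-(benzyloxy)-3-methoxyphenyl]-6-[3,4-bis(benzyloxy)phenyl]tetrahydro-1H,3H-furo[3,4-c]furan-1-imine F4, while the trans epimer equilibrates through the nitrile anion. Dilute aqueous AcOH hydrolyses F4 to 12.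

Second, step 3. Epoxide 5 is a p-alkoxybenzylic epoxide and may open under the titanium conditions or on silica. The fallback sets out from 1 and returns at 9. Vinylmagnesium bromide (THF, 0 °C) gives racemic 1-[4-(benzyloxy)-3-methoxyphenyl]prop-2-en-1-ol F5. Sharpless kinetic resolution with the same Ti(OiPr)4/L-(+)-DIPT system (0.6 equiv t-BuOOH) epoxidises the (R)-alcohol to (S)-[4-(benzyloxy)-3-methoxyphenyl][(R)-oxiran-2-yl]methanol F6, whose epoxide is terminal and not benzylic and so survives isolation. F6 is charged in place of 5 in step 5 and pre-stirred with the KOt-Bu before 8 is added. Payne rearrangement (inversion at C8) turns its alkoxide into the alkoxide of 5, which adds to 8 and rejoins the route at 9.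

Third, step 7. Hydrogenolysis could also cleave the C7 benzylic hydroxyl or the C7'–O bond of the ring. The fallback sets out from 13 and returns at 14. Both hydroxyls are silylated (TBSOTf, 2,6-lutidine, CH2Cl2, 0 °C) to give the 7,9'-bis-O-tert-butyldimethylsilyl ether of 13 F7. The benzyl ethers are then removed (H2, 10% Pd/C, EtOAc) with the benzylic oxygen shielded, to give the 7,9'-bis-O-tert-butyldimethylsilyl ether of 14 F8. TBAF buffered with AcOH (THF, 0 °C) releases 14.

**Further compounds**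
F1 | step 5 | (S)-3-[3,4-bis(benzyloxy)phenyl]-3-hydroxypropanenitrile | N#CC[C@H](O)c1ccc(OCc2ccccc2)c(OCc3ccccc3)c1
F2 | step 5 | [(2S,3S)-3-[4-(benzyloxy)-3-methoxyphenyl]oxiran-2-yl]methyl 4-methylbenzenesulfonate | Cc1ccc(cc1)S(=O)(=O)OC[C@@H]2O[C@H]2c3ccc(OCc4ccccc4)c(OC)c3
F3 | step 5 | (S)-3-[3,4-bis(benzyloxy)phenyl]-3-{[(2S,3S)-3-[4-(benzyloxy)-3-methoxyphenyl]oxiran-2-yl]methoxy}propanenitrile | N#CC[C@H](OC[C@@H]1O[C@H]1c2ccc(OCc3ccccc3)c(OC)c2)c4ccc(OCc5ccccc5)c(OCc6ccccc6)c4
F4 | step 5 | (3R,3aR,6S,6aS)-3-[4-(benzyloxy)-3-methoxyphenyl]-6-[3,4-bis(benzyloxy)phenyl]tetrahydro-1H,3H-furo[3,4-c]furan-1-imine | COc1cc([C@@H]2OC(=N)[C@H]3[C@@H]2CO[C@@H]3c4ccc(OCc5ccccc5)c(OCc6ccccc6)c4)ccc1OCc7ccccc7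
F5 | step 3 | 1-[4-(benzyloxy)-3-methoxyphenyl]prop-2-en-1-ol (racemic) | C=CC(O)c1ccc(OCc2ccccc2)c(OC)c1
F6 | step 3 | (S)-[4-(benzyloxy)-3-methoxyphenyl][(R)-oxiran-2-yl]methanol | O[C@@H](c1ccc(OCc2ccccc2)c(OC)c1)[C@H]1CO1
F7 | step 7 | 7,9'-bis-O-tert-butyldimethylsilyl ether of 13 | COc1cc([C@H](O[Si](C)(C)C(C)(C)C)[C@H]2CO[C@H](c3ccc(OCc4ccccc4)c(OCc5ccccc5)c3)[C@H]2CO[Si](C)(C)C(C)(C)C)ccc1OCc6ccccc6
F8 | step 7 | 7,9'-bis-O-tert-butyldimethylsilyl ether of 14 | COc1cc([C@H](O[Si](C)(C)C(C)(C)C)[C@H]2CO[C@H](c3ccc(O)c(O)c3)[C@H]2CO[Si](C)(C)C(C)(C)C)ccc1O
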